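**Plan**

1. Cuts (carotenoid numbering, primed for the ε half): the sp2–sp2 single bonds C10–C11 and C10′–C11′ that flank the C11–C11′ pentaene, then the two ester C–O bonds. This gives a β-ring C14 dienyl iodide (3-myristate), an ε-ring C14 dienyl iodide (3′-palmitate) and a C12 pentaene carrying SnBu3 at C11′ and Bpin at C11.
2. Enabling feature: both six-membered rings end in the same (E)-C9(Me)=C10H unit, and the chain from C11 to C11′ is a C2-symmetric pentaene equal to commercial C10-dialdehyde plus one carbon per end. A tin/boron-differentiated linchpin can therefore take up two different alkenyl iodides in one flask.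
3. Forward order: no ring is formed. The ε-end comes from (R)-α-ionone (steps 1–5), the β-end from (4R,6R)-actinol (steps 6–12), the linchpin from C10-dialdehyde (steps 13–15). The three-component union follows: Stille at C10′–C11′, then Suzuki–Miyaura at C10–C11 last.
4. Each ring fragment is acylated before the union, so the two hydroxyls never have to be told apart.
5. Stereochemistry: C3 from actinol; C6′ from (R)-α-ionone; C3′ by hydride attack anti to the axial C1′ methyl (trans to the side chain). The C9/C9′ alkenes come from syn-methylalumination, the C11/C11′ alkenes from E-selective chromium(II) olefination, the C7/C7′ alkenes from the Heck step and from α-ionone; the couplings are stereoretentive.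

Key step: step 16

Remark: (R)-α-ionone and (4R,6R)-4-hydroxy-2,2,6-trimethylcyclohexanone are assumed to be purchased as single enantiomers; all polyene intermediates are handled under argon in the dark.

**Route**

Step 1
Reactants: 1 (R)-α-ionone
Product: 3 (6R)-6-[(1E)-but-1-en-3-yn-1-yl]-1,5,5-trimethylcyclohex-1-ene, via enol diethyl phosphate 2 (not isolated)
Conditions: LDA (1.1 equiv), THF, −78 °C; ClP(O)(OEt)2, −78 °C → rt; then LDA (2.3 equiv), THF, −78 °C → rt; H2O
Reagents that add atoms: none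
Why: Kinetic deprotonation at the acetyl methyl group, O-phosphorylation and base-induced elimination of diethyl phosphate (methyl ketone to terminal alkyne through the enol phosphate) should give the enyne, the C6′ stereocentre never being part of the enolate.

Step 2
Reactants: 3 (6R)-6-[(1E)-but-1-en-3-yn-1-yl]-1,5,5-trimethylcyclohex-1-ene
Product: 4 (4R)-4-[(1E)-but-1-en-3-yn-1-yl]-3,5,5-trimethylcyclohex-2-en-1-one
Conditions: t-BuOOH (70% aq., 5 equiv), Rh2(cap)4 (1 mol %), NaHCO3, CH2Cl2, rt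
Reagents that add atoms: tert-butyl hydroperoxide, CC(C)(C)OO
Why: Radical allylic oxidation (peroxyl H-abstraction, mixed peroxide, collapse to the enone) should take the only ring allylic methylene, C3′, because the doubly allylic C6′–H is tertiary and shielded by the gem-dimethyl and C5′-methyl groups, as in the C3 oxidation of α-ionone itself.

Step 3
Reactants: 4 (4R)-4-[(1E)-but-1-en-3-yn-1-yl]-3,5,5-trimethylcyclohex-2-en-1-one
Product: 5 (1R,4R)-4-[(1E)-but-1-en-3-yn-1-yl]-3,5,5-trimethylcyclohex-2-en-1-ol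
Conditions: L-Selectride (1.2 equiv), THF, −78 °C; H2O
Reagents that add atoms: none
Why: 1,2-Reduction of the β,β-disubstituted cyclohexenone by a bulky borohydride: with the side chain pseudo-axial on C6′ (avoiding A(1,2) strain with the C5′ methyl) the axial C1′ methyl lies on the opposite face and blocks it 1,3 to the carbonyl, so hydride should enter syn to the side chain and set the C3′ hydroxyl trans to it, (3′R).

Step 4
Reactants: 5 (1R,4R)-4-[(1E)-but-1-en-3-yn-1-yl]-3,5,5-trimethylcyclohex-2-en-1-ol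
Product: 7 (1R,4R)-4-[(1E,3E)-4-iodo-3-methylbuta-1,3-dien-1-yl]-3,5,5-trimethylcyclohex-2-en-1-ol, via O-aluminated alkenylalane 6 (not isolated)
Conditions: Me3Al (4 equiv), Cp2ZrCl2 (0.3 equiv), CH2Cl2, 0 °C → rt; then I2 (1.5 equiv), THF, −30 → 0 °C; aq. Rochelle salt
Reagents that add atoms: trimethylaluminium, C[Al](C)C; iodine, II
Why: Zirconium-catalysed carboalumination (Negishi) adds methyl and aluminium syn across the terminal alkyne with methyl at the internal carbon, the hydroxyl being carried as its dimethylaluminium alkoxide, and iodinolysis of the alkenyl C–Al bond with retention should give the (E)-C9′(Me)=C10′H–I unit.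

Step 5
Reactants: 7 (1R,4R)-4-[(1E,3E)-4-iodo-3-methylbuta-1,3-dien-1-yl]-3,5,5-trimethylcyclohex-2-en-1-ol
Product: 8 (1R,4R)-4-[(1E,3E)-4-iodo-3-methylbuta-1,3-dien-1-yl]-3,5,5-trimethylcyclohex-2-en-1-yl hexadecanoate
Conditions: palmitoyl chloride (1.3 equiv), pyridine, DMAP (cat.), CH2Cl2, 0 °C → rt
Reagents that add atoms: palmitoyl chloride, CCCCCCCCCCCCCCCC(=O)Cl
Why: DMAP-catalysed O-acylation of the secondary allylic alcohol takes place at oxygen with retention at C3′ and leaves the dienyl iodide untouched.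

Step 6
Reactants: 9 (4R,6R)-4-hydroxy-2,2,6-trimethylcyclohexan-1-one (actinol)
Product: 10 (4R,6R)-4-[(tert-butyldimethylsilyl)oxy]-2,2,6-trimethylcyclohexan-1-one
Conditions: TBSCl, imidazole, DMF, rt
Reagents that add atoms: tert-butyldimethylsilyl chloride, CC(C)(C)[Si](C)(C)Cl
Why: Standard silylation masks the secondary alcohol for the strongly basic steps that follow.

Step 7
Reactants: 10 (4R,6R)-4-[(tert-butyldimethylsilyl)oxy]-2,2,6-trimethylcyclohexan-1-one
Product: 11 (4R)-4-[(tert-butyldimethylsilyl)oxy]-2,6,6-trimethylcyclohex-1-en-1-yl trifluoromethanesulfonate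
Conditions: LDA, THF, −78 → 0 °C; PhNTf2, 0 °C → rt
Reagents that add atoms: N-phenylbis(trifluoromethanesulfonimide), O=S(=O)(N(c1ccccc1)S(=O)(=O)C(F)(F)F)C(F)(F)F
Why: Enolisation is possible only toward the methyl-bearing α-carbon (the other α-carbon is quaternary), so O-sulfonylation should give the single tetrasubstituted enol triflate, with the carbinol centre untouched.

Step 8
Reactants: 11 (4R)-4-[(tert-butyldimethylsilyl)oxy]-2,6,6-trimethylcyclohex-1-en-1-yl trifluoromethanesulfonate; 12 but-3-en-2-one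
Product: 13 (3E)-4-[(4R)-4-[(tert-butyldimethylsilyl)oxy]-2,6,6-trimethylcyclohex-1-en-1-yl]but-3-en-2-one
Conditions: 12 (3 equiv), Pd(OAc)2 (5 mol %), PPh3 (10 mol %), Et3N, DMF, 70 °C
Reagents that add atoms: none
Why: Heck reaction of the enol triflate (oxidative addition, syn-insertion into the enone alkene, syn-β-hydride elimination) should give the (E)-dienone, the silyl ether of (3R)-3-hydroxy-β-ionone.

Step 9
Reactants: 13 (3E)-4-[(4R)-4-[(tert-butyldimethylsilyl)oxy]-2,6,6-trimethylcyclohex-1-en-1-yl]but-3-en-2-one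
Product: 15 tert-butyl{[(1R)-4-[(1E)-but-1-en-3-yn-1-yl]-3,5,5-trimethylcyclohex-3-en-1-yl]oxy}dimethylsilane, via enol diethyl phosphate 14 (not isolated)
Conditions: LDA (1.1 equiv), THF, −78 °C; ClP(O)(OEt)2, −78 °C → rt; then LDA (2.3 equiv), THF, −78 °C → rt; H2O
Reagents that add atoms: none
Why: The same methyl ketone to terminal alkyne conversion through the enol phosphate as in step 1, on a β-ionone-type dienone that is deprotonated kinetically at the acetyl methyl group.

Step 10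
Reactants: 15 tert-butyl{[(1R)-4-[(1E)-but-1-en-3-yn-1-yl]-3,5,5-trimethylcyclohex-3-en-1-yl]oxy}dimethylsilane
Product: 17 tert-butyl{[(1R)-4-[(1E,3E)-4-iodo-3-methylbuta-1,3-dien-1-yl]-3,5,5-trimethylcyclohex-3-en-1-yl]oxy}dimethylsilane, via alkenylalane 16 (not isolated)
Conditions: Me3Al (2 equiv), Cp2ZrCl2 (0.3 equiv), CH2Cl2, rt; then I2 (1.3 equiv), THF, −30 → 0 °C
Reagents that add atoms: trimethylaluminium, C[Al](C)C; iodine, II
Why: Zirconium-catalysed syn-carboalumination (Negishi) of the conjugated terminal alkyne followed by iodinolysis with retention should give the (E)-C9(Me)=C10H–I dienyl iodide.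

Step 11
Reactants: 17 tert-butyl{[(1R)-4-[(1E,3E)-4-iodo-3-methylbuta-1,3-dien-1-yl]-3,5,5-trimethylcyclohex-3-en-1-yl]oxy}dimethylsilane
Product: 18 (1R)-4-[(1E,3E)-4-iodo-3-methylbuta-1,3-dien-1-yl]-3,5,5-trimethylcyclohex-3-en-1-ol
Conditions: TBAF, THF, 0 °C → rt
Reagents that add atoms: none
Why: Fluoride cleaves the secondary silyl ether, and the dienyl iodide is inert to TBAF.

Step 12
Reactants: 18 (1R)-4-[(1E,3E)-4-iodo-3-methylbuta-1,3-dien-1-yl]-3,5,5-trimethylcyclohex-3-en-1-ol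
Product: 19 (1R)-4-[(1E,3E)-4-iodo-3-methylbuta-1,3-dien-1-yl]-3,5,5-trimethylcyclohex-3-en-1-yl tetradecanoate
Conditions: myristoyl chloride (1.3 equiv), pyridine, DMAP (cat.), CH2Cl2, 0 °C → rt
Reagents that add atoms: myristoyl chloride, CCCCCCCCCCCCCC(=O)Cl
Why: DMAP-catalysed O-acylation of the unhindered secondary alcohol with retention at C3.

Step 13
Reactants: 20 diiodomethane
Product: 21 tributyl(diiodomethyl)stannane
Conditions: LiHMDS, THF/Et2O, −78 °C; Bu3SnCl, −78 °C → rt
Reagents that add atoms: tributyltin chloride, CCCC[Sn](Cl)(CCCC)CCCC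
Why: Low-temperature deprotonation of diiodomethane and trapping of the carbenoid at carbon by the tin chloride (carbenoid stannylation) should outrun α-elimination.

Step 14
Reactants: 22 (2E,4E,6E)-2,7-dimethylocta-2,4,6-trienedial (C10-dialdehyde)
Product: 23 (2E,4E,6E,8E)-2,7-dimethyl-9-(4,4,5,5-tetramethyl-1,3,2-dioxaborolan-2-yl)nona-2,4,6,8-tetraenal
Conditions: 22 (3 equiv), Cl2CHBpin (1 equiv), CrCl2 (6 equiv), LiI (3 equiv), THF, rt; excess 22 recovered
Reagents that add atoms: 2-(dichloromethyl)-4,4,5,5-tetramethyl-1,3,2-dioxaborolane, ClC(Cl)B1OC(C)(C)C(C)(C)O1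
Why: Takai–Utimoto-type chromium(II) olefination with the gem-dihalomethylboronate (gem-dichromium addition to the aldehyde, then elimination) is E-selective, and the excess of the symmetric dialdehyde should hold the reaction at mono-olefination.

Step 15
Reactants: 23 (2E,4E,6E,8E)-2,7-dimethyl-9-(4,4,5,5-tetramethyl-1,3,2-dioxaborolan-2-yl)nona-2,4,6,8-tetraenal; 21 tributyl(diiodomethyl)stannane
Product: 24 tributyl[(1E,3E,5E,7E,9E)-3,8-dimethyl-10-(4,4,5,5-tetramethyl-1,3,2-dioxaborolan-2-yl)deca-1,3,5,7,9-pentaen-1-yl]stannane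
Conditions: 21 (2 equiv), CrCl2 (8 equiv), DMF/THF, rt; chromatography on Et3N-deactivated silica
Reagents that add atoms: none
Why: The same chromium(II) gem-dimetal olefination with the stannyl gem-diiodide should turn the remaining aldehyde into the (E)-alkenylstannane, the alkenylboronate being inert to chromium(II).

Step 16
Reactants: 8 (1R,4R)-4-[(1E,3E)-4-iodo-3-methylbuta-1,3-dien-1-yl]-3,5,5-trimethylcyclohex-2-en-1-yl hexadecanoate; 24 tributyl[(1E,3E,5E,7E,9E)-3,8-dimethyl-10-(4,4,5,5-tetramethyl-1,3,2-dioxaborolan-2-yl)deca-1,3,5,7,9-pentaen-1-yl]stannane; 19 (1R)-4-[(1E,3E)-4-iodo-3-methylbuta-1,3-dien-1-yl]-3,5,5-trimethylcyclohex-3-en-1-yl tetradecanoate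
Product: 26 (3R,3′R,6′R)-β,ε-carotene-3,3′-diol 3-tetradecanoate 3′-hexadecanoate (CNP0230054.1), via C26 heptaenyl pinacol boronate 25 (not isolated)
Conditions: 8 (1.0 equiv), 24 (1.0 equiv), Pd2(dba)3 (5 mol %), AsPh3 (40 mol %), degassed DMF/THF, rt, dark; then 19 (1.05 equiv), PdCl2(dppf) (5 mol %), aq. K3PO4 (3 M, 3 equiv), rt, dark
Reagents that add atoms: none
Why: Oxidative addition of Pd(0) into the C10′–I bond of 8, tin-to-palladium transmetalation at the stannyl end of 24 and reductive elimination form C10′–C11′ and leave the boronate end untouched, because an alkenyl–Bpin does not transmetalate without base; adding 19 and aqueous phosphate then starts a second cycle in which oxidative addition into the C10–I bond of 19, base-assisted boron-to-palladium transmetalation of 25 and reductive elimination form the C10–C11 bond between the C26 and C14 halves. The closest known reaction type is the one-pot Stille/Suzuki–Miyaura coupling of a stannyl/boryl-differentiated diene linchpin with two different alkenyl halides. No ring is closed and no stereocentre is created; the nine chain double bonds should keep their geometry because both couplings are stereoretentive at sp2 carbon and run at room temperature in the dark. The selectivity needed is tin-over-boron chemoselectivity in the first stage, secured by the two different metals on the linchpin, base-free conditions and 1:1 stoichiometry, so that 8 is consumed before 19 and base are added. Oxidative addition into the alkenyl iodides is expected to be much faster than ionisation of the allylic palmitate at C3′, and phosphate at room temperature should spare both secondary esters.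

**Compound list**

1 | (R)-α-ionone, (3E)-4-[(1R)-2,6,6-trimethylcyclohex-2-en-1-yl]but-3-en-2-one | C1C=C(C)[C@H](/C=C/C(C)=O)C(C)(C)C1 | starting material
2 | diethyl (3E)-4-[(1R)-2,6,6-trimethylcyclohex-2-en-1-yl]buta-1,3-dien-2-yl phosphate | C1C=C(C)[C@H](/C=C/C(=C)OP(=O)(OCC)OCC)C(C)(C)C1 | intermediate
3 | (6R)-6-[(1E)-but-1-en-3-yn-1-yl]-1,5,5-trimethylcyclohex-1-ene | C1C=C(C)[C@H](/C=C/C#C)C(C)(C)C1 | intermediate
4 | (4R)-4-[(1E)-but-1-en-3-yn-1-yl]-3,5,5-trimethylcyclohex-2-en-1-one | O=C1C=C(C)[C@H](/C=C/C#C)C(C)(C)C1 | intermediate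
5 | (1R,4R)-4-[(1E)-but-1-en-3-yn-1-yl]-3,5,5-trimethylcyclohex-2-en-1-ol (hydroxyl trans to side chain) | O[C@H]1C=C(C)[C@H](/C=C/C#C)C(C)(C)C1 | intermediate
6 | dimethylaluminium (1R,4R)-4-[(1E,3E)-4-(dimethylalumanyl)-3-methylbuta-1,3-dien-1-yl]-3,5,5-trimethylcyclohex-2-en-1-olate | C[Al](C)O[C@H]1C=C(C)[C@H](/C=C/C(C)=C/[Al](C)C)C(C)(C)C1 | intermediate
7 | (1R,4R)-4-[(1E,3E)-4-iodo-3-methylbuta-1,3-dien-1-yl]-3,5,5-trimethylcyclohex-2-en-1-ol | O[C@H]1C=C(C)[C@H](/C=C/C(C)=C/I)C(C)(C)C1 | intermediate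
8 | (1R,4R)-4-[(1E,3E)-4-iodo-3-methylbuta-1,3-dien-1-yl]-3,5,5-trimethylcyclohex-2-en-1-yl hexadecanoate (ε-end iodide) | CCCCCCCCCCCCCCCC(=O)O[C@H]1C=C(C)[C@H](/C=C/C(C)=C/I)C(C)(C)C1 | intermediate
9 | (4R,6R)-4-hydroxy-2,2,6-trimethylcyclohexan-1-one (actinol) | O=C1[C@H](C)C[C@@H](O)CC1(C)C | starting material
10 | (4R,6R)-4-[(tert-butyldimethylsilyl)oxy]-2,2,6-trimethylcyclohexan-1-one | O=C1[C@H](C)C[C@@H](O[Si](C)(C)C(C)(C)C)CC1(C)C | intermediate
11 | (4R)-4-[(tert-butyldimethylsilyl)oxy]-2,6,6-trimethylcyclohex-1-en-1-yl trifluoromethanesulfonate | O=S(=O)(OC1=C(C)C[C@@H](O[Si](C)(C)C(C)(C)C)CC1(C)C)C(F)(F)F | intermediate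
12 | but-3-en-2-one (methyl vinyl ketone) | C=CC(C)=O | starting material
13 | (3E)-4-[(4R)-4-[(tert-butyldimethylsilyl)oxy]-2,6,6-trimethylcyclohex-1-en-1-yl]but-3-en-2-one | CC(=O)/C=C/C1=C(C)C[C@@H](O[Si](C)(C)C(C)(C)C)CC1(C)C | intermediate
14 | diethyl (3E)-4-[(4R)-4-[(tert-butyldimethylsilyl)oxy]-2,6,6-trimethylcyclohex-1-en-1-yl]buta-1,3-dien-2-yl phosphate | C=C(OP(=O)(OCC)OCC)/C=C/C1=C(C)C[C@@H](O[Si](C)(C)C(C)(C)C)CC1(C)C | intermediate
15 | tert-butyl{[(1R)-4-[(1E)-but-1-en-3-yn-1-yl]-3,5,5-trimethylcyclohex-3-en-1-yl]oxy}dimethylsilane | C#C/C=C/C1=C(C)C[C@@H](O[Si](C)(C)C(C)(C)C)CC1(C)C | intermediate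
16 | {(1E,3E)-4-[(4R)-4-[(tert-butyldimethylsilyl)oxy]-2,6,6-trimethylcyclohex-1-en-1-yl]-2-methylbuta-1,3-dien-1-yl}dimethylalumane | C[Al](C)/C=C(C)/C=C/C1=C(C)C[C@@H](O[Si](C)(C)C(C)(C)C)CC1(C)C | intermediate
17 | tert-butyl{[(1R)-4-[(1E,3E)-4-iodo-3-methylbuta-1,3-dien-1-yl]-3,5,5-trimethylcyclohex-3-en-1-yl]oxy}dimethylsilane | I/C=C(C)/C=C/C1=C(C)C[C@@H](O[Si](C)(C)C(C)(C)C)CC1(C)C | intermediate
18 | (1R)-4-[(1E,3E)-4-iodo-3-methylbuta-1,3-dien-1-yl]-3,5,5-trimethylcyclohex-3-en-1-ol | I/C=C(C)/C=C/C1=C(C)C[C@@H](O)CC1(C)C | intermediate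
19 | (1R)-4-[(1E,3E)-4-iodo-3-methylbuta-1,3-dien-1-yl]-3,5,5-trimethylcyclohex-3-en-1-yl tetradecanoate (β-end iodide) | I/C=C(C)/C=C/C1=C(C)C[C@@H](OC(=O)CCCCCCCCCCCCC)CC1(C)C | intermediate
20 | diiodomethane | ICI | starting material
21 | tributyl(diiodomethyl)stannane | CCCC[Sn](CCCC)(CCCC)C(I)I | intermediate
22 | (2E,4E,6E)-2,7-dimethylocta-2,4,6-trienedial | O=C/C(C)=C/C=C/C=C(C)/C=O | starting material
23 | (2E,4E,6E,8E)-2,7-dimethyl-9-(4,4,5,5-tetramethyl-1,3,2-dioxaborolan-2-yl)nona-2,4,6,8-tetraenal | O=C/C(C)=C/C=C/C=C(C)/C=C/B1OC(C)(C)C(C)(C)O1 | intermediate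
24 | tributyl[(1E,3E,5E,7E,9E)-3,8-dimethyl-10-(4,4,5,5-tetramethyl-1,3,2-dioxaborolan-2-yl)deca-1,3,5,7,9-pentaen-1-yl]stannane | CCCC[Sn](CCCC)(CCCC)/C=C/C(C)=C/C=C/C=C(C)/C=C/B1OC(C)(C)C(C)(C)O1 | intermediate
25 | (1R,4R)-4-[(1E,3E,5E,7E,9E,11E,13E)-3,7,12-trimethyl-14-(4,4,5,5-tetramethyl-1,3,2-dioxaborolan-2-yl)tetradeca-1,3,5,7,9,11,13-heptaen-1-yl]-3,5,5-trimethylcyclohex-2-en-1-yl hexadecanoate | CCCCCCCCCCCCCCCC(=O)O[C@H]1C=C(C)[C@H](/C=C/C(C)=C/C=C/C(C)=C/C=C/C=C(C)/C=C/B2OC(C)(C)C(C)(C)O2)C(C)(C)C1 | intermediate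
26 | (3R,3′R,6′R)-β,ε-carotene-3,3′-diol 3-tetradecanoate 3′-hexadecanoate (lutein 3-myristate 3′-palmitate, CNP0230054.1) | CCCCCCCCCCCCCCCC(=O)O[C@H]1C=C(C)[C@H](/C=C/C(C)=C/C=C/C(C)=C/C=C/C=C(C)/C=C/C=C(C)/C=C/C2=C(C)C[C@@H](OC(=O)CCCCCCCCCCCCC)CC2(C)C)C(C)(C)C1 | target

**Step count and risks**

Total steps: 16. Longest linear sequence: 8 (steps 6–12, then step 16).

Steps most likely to fail:

1. Step 16. The risk is loss of tin-over-boron chemoselectivity, or protodemetalation and E/Z drift of the bis-metallated pentaene, during the long one-flask sequence. The fallback gives up the tin/boron linchpin and builds the chain in separate two-component stages; it sets out from 23 and 8 and rejoins the route at 25. Suzuki–Miyaura coupling of boronate aldehyde 23 with iodide 8 (PdCl2(dppf), aq. K3PO4, THF, rt) should give the ε-side aldehyde (1R,4R)-4-[(1E,3E,5E,7E,9E,11E)-3,7,12-trimethyl-13-oxotrideca-1,3,5,7,9,11-hexaen-1-yl]-3,5,5-trimethylcyclohex-2-en-1-yl hexadecanoate F1. Chromium(II) olefination of this aldehyde with Cl2CHBpin (CrCl2, LiI, THF) should give boronate 25, now isolated. A separate Suzuki–Miyaura coupling of 25 with 19 then forms C10–C11 and gives 26.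

2. Step 2. The risk is competing hydrogen abstraction at the doubly allylic C6′–H, or peroxyl-radical addition to the conjugated enyne, in place of clean C3′ oxidation. The fallback oxygenates C3′ enzymatically before the alkyne is made; it sets out from 1 and rejoins at 5, so that steps 2 and 3 are bypassed. A cytochrome P450 monooxygenase (an engineered P450 BM3 variant of the kind that hydroxylates α-ionone at C3 trans to the side chain; whole cells, glucose/glucose dehydrogenase for NADPH recycling, air, phosphate buffer, 30 °C) should convert 1 into (3E)-4-[(1R,4R)-4-hydroxy-2,6,6-trimethylcyclohex-2-en-1-yl]but-3-en-2-one F2. Silylation (TBSCl, imidazole, DMF) gives (3E)-4-[(1R,4R)-4-[(tert-butyldimethylsilyl)oxy]-2,6,6-trimethylcyclohex-2-en-1-yl]but-3-en-2-one F3. The step-1 sequence (LDA; ClP(O)(OEt)2; LDA) then passes through diethyl (3E)-4-[(1R,4R)-4-[(tert-butyldimethylsilyl)oxy]-2,6,6-trimethylcyclohex-2-en-1-yl]buta-1,3-dien-2-yl phosphate F4 to tert-butyl{[(1R,4R)-4-[(1E)-but-1-en-3-yn-1-yl]-3,5,5-trimethylcyclohex-2-en-1-yl]oxy}dimethylsilane F5, and TBAF in THF releases 5.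

3. Step 3. The risk is poor or reversed facial selectivity of hydride delivery, giving the C3′ epimer. The fallback uses the epimer productively by inverting C3′ in the esterification; it sets out from 4 and rejoins at 8. Should reduction of 4 deliver mainly the cis alcohol (1S,4R)-4-[(1E)-but-1-en-3-yn-1-yl]-3,5,5-trimethylcyclohex-2-en-1-ol F6, this is taken through the step-4 conditions, via dimethylaluminium (1S,4R)-4-[(1E,3E)-4-(dimethylalumanyl)-3-methylbuta-1,3-dien-1-yl]-3,5,5-trimethylcyclohex-2-en-1-olate F7, to (1S,4R)-4-[(1E,3E)-4-iodo-3-methylbuta-1,3-dien-1-yl]-3,5,5-trimethylcyclohex-2-en-1-ol F8. Mitsunobu esterification of this alcohol with palmitic acid (PPh3, DIAD, THF, 0 °C) should install the palmitate with inversion at C3′ and give 8 directly; SN2′ attack is disfavoured because the distal alkene carbon is fully substituted.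

Further compounds
F1 | step 16 | (1R,4R)-4-[(1E,3E,5E,7E,9E,11E)-3,7,12-trimethyl-13-oxotrideca-1,3,5,7,9,11-hexaen-1-yl]-3,5,5-trimethylcyclohex-2-en-1-yl hexadecanoate | CCCCCCCCCCCCCCCC(=O)O[C@H]1C=C(C)[C@H](/C=C/C(C)=C/C=C/C(C)=C/C=C/C=C(C)/C=O)C(C)(C)C1
F2 | step 2 | (3E)-4-[(1R,4R)-4-hydroxy-2,6,6-trimethylcyclohex-2-en-1-yl]but-3-en-2-one | O[C@H]1C=C(C)[C@H](/C=C/C(C)=O)C(C)(C)C1
F3 | step 2 | (3E)-4-[(1R,4R)-4-[(tert-butyldimethylsilyl)oxy]-2,6,6-trimethylcyclohex-2-en-1-yl]but-3-en-2-one | CC(C)(C)[Si](C)(C)O[C@H]1C=C(C)[C@H](/C=C/C(C)=O)C(C)(C)C1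
F4 | step 2 | diethyl (3E)-4-[(1R,4R)-4-[(tert-butyldimethylsilyl)oxy]-2,6,6-trimethylcyclohex-2-en-1-yl]buta-1,3-dien-2-yl phosphate | CC(C)(C)[Si](C)(C)O[C@H]1C=C(C)[C@H](/C=C/C(=C)OP(=O)(OCC)OCC)C(C)(C)C1
F5 | step 2 | tert-butyl{[(1R,4R)-4-[(1E)-but-1-en-3-yn-1-yl]-3,5,5-trimethylcyclohex-2-en-1-yl]oxy}dimethylsilane | CC(C)(C)[Si](C)(C)O[C@H]1C=C(C)[C@H](/C=C/C#C)C(C)(C)C1
F6 | step 3 | (1S,4R)-4-[(1E)-but-1-en-3-yn-1-yl]-3,5,5-trimethylcyclohex-2-en-1-ol | O[C@@H]1C=C(C)[C@H](/C=C/C#C)C(C)(C)C1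
F7 | step 3 | dimethylaluminium (1S,4R)-4-[(1E,3E)-4-(dimethylalumanyl)-3-methylbuta-1,3-dien-1-yl]-3,5,5-trimethylcyclohex-2-en-1-olate | C[Al](C)O[C@@H]1C=C(C)[C@H](/C=C/C(C)=C/[Al](C)C)C(C)(C)C1
F8 | step 3 | (1S,4R)-4-[(1E,3E)-4-iodo-3-methylbuta-1,3-dien-1-yl]-3,5,5-trimethylcyclohex-2-en-1-ol | O[C@@H]1C=C(C)[C@H](/C=C/C(C)=C/I)C(C)(C)C1
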